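The oxane ring is disconnected at O1–C2 and C3–C4 into a β-hydroxy aldehyde (O1, C6, C5, C4) and the styrene C2=C3 of a 3-substituted 1,5-diarylpenta-1,4-diene. A scandium triflate-promoted Prins-type [4+2] annulation joins both fragments: the electron-rich 4-silyloxystyryl arm attacks the aldehyde and the C6 hydroxyl traps the C2 cation, which the para-oxygenated phenyl ring on C2 stabilises as a quinone methide. The second styryl arm, the future free (E)-alkene, is switched off as an aryl pivalate. C6 and the C7/C8 pair are set beforehand by allylborations; C3 and C4 are then secured through the C4 ketone.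

Key step: step 12

Remark: atom labels follow the oxane ring of the target (O1, C2 aryl-bearing, C3, C4 carbinol, C5, C6 arylethyl-bearing); C7 is the methine on C3 and C8 the side-chain carbinol carbon. (R)-TRIP is (R)-3,3'-bis(2,4,6-triisopropylphenyl)-1,1'-binaphthyl-2,2'-diyl hydrogen phosphate and is assumed to direct Re-face allylation of aliphatic aldehydes as it does for benzaldehyde.

Step 1
Reactants: 1 4-iodophenol
Product: 2 4-iodophenyl pivalate
Conditions: PivCl, Et3N, DMAP (cat.), CH2Cl2, 0 °C to rt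
Reagents that add atoms: pivaloyl chloride CC(C)(C)C(Cl)=O
Why: O-acylation of the phenol under nucleophilic catalysis should give the hindered, electron-withdrawing aryl ester that serves three fragments.

Step 2
Reactants: 2 4-iodophenyl pivalate; 3 allyl alcohol
Product: 4 4-(3-oxopropyl)phenyl pivalate
Conditions: Pd(OAc)2 (3 mol %), Bu4NCl, NaHCO3, DMF, 45 °C
Reagents that add atoms: none
Why: Heck arylation of allyl alcohol under ligand-free phase-transfer conditions, with β-hydride elimination toward the carbinol and enol–aldehyde tautomerism, should give the 3-arylpropanal.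

Step 3
Reactants: 4 4-(3-oxopropyl)phenyl pivalate
Product: 5 4-[(3S)-3-hydroxyhex-5-en-1-yl]phenyl pivalate
Conditions: allylboronic acid pinacol ester, (R)-TRIP (5 mol %), toluene, −30 °C; aqueous work-up
Reagents that add atoms: allylboronic acid pinacol ester C=CCB1OC(C)(C)C(C)(C)O1
Why: chiral phosphoric acid-catalysed allylboration through a closed chair transition state should add allyl to the Re face of the aldehyde and set the 3S carbinol (the future C6).

Step 4
Reactants: 5 4-[(3S)-3-hydroxyhex-5-en-1-yl]phenyl pivalate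
Product: 6 4-[(3S)-3-hydroxy-5-oxopentyl]phenyl pivalate
Conditions: O3, CH2Cl2, −78 °C; then PPh3, −78 °C to rt; used directly
Reagents that add atoms: ozone [O-][O+]=O
Why: ozonolysis with reductive work-up should cleave only the terminal alkene (the acyloxy arene is deactivated) and leave the carbinol stereocentre untouched.

Step 5
Reactants: 2 4-iodophenyl pivalate; 7 but-3-en-1-ol
Product: 8 4-(4-oxobutyl)phenyl pivalate
Conditions: Pd(OAc)2 (3 mol %), LiCl, LiOAc, Bu4NCl, DMF, 70 °C
Reagents that add atoms: none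
Why: Heck arylation of the homoallylic alcohol followed by palladium hydride chain-walking to the enol (redox-relay Heck reaction) should give the 4-arylbutanal.

Step 6
Reactants: 2 4-iodophenyl pivalate; 9 acrolein
Product: 10 4-[(1E)-3-oxoprop-1-en-1-yl]phenyl pivalate
Conditions: Pd(OAc)2 (3 mol %), Bu4NCl, NaHCO3, DMF, 40 °C
Reagents that add atoms: none
Why: Heck arylation of acrolein with syn β-hydride elimination should give the (E)-cinnamaldehyde.

Step 7
Reactants: 10 4-[(1E)-3-oxoprop-1-en-1-yl]phenyl pivalate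
Product: 11 4-[(1E)-3-hydroxypenta-1,4-dien-1-yl]phenyl pivalate (racemic)
Conditions: vinylMgBr, THF, −78 °C; then H2O
Reagents that add atoms: vinylmagnesium bromide C=C[Mg]Br
Why: 1,2-addition of the Grignard reagent to the enal at low temperature should be chemoselective over the hindered aryl pivalate; the racemic carbinol centre is erased in step 8.

Step 8
Reactants: 11 4-[(1E)-3-hydroxypenta-1,4-dien-1-yl]phenyl pivalate
Product: 12 4-[(1E,3E)-5-(4,4,5,5-tetramethyl-1,3,2-dioxaborolan-2-yl)penta-1,3-dien-1-yl]phenyl pivalate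
Conditions: B2pin2, Pd(MeCN)4(BF4)2 (5 mol %), DMSO–MeOH, 40 °C
Reagents that add atoms: bis(pinacolato)diboron CC1(C)OB(OC1(C)C)B1OC(C)(C)C(C)(C)O1
Why: palladium-catalysed borylation of the allylic alcohol through a pentadienyl-palladium intermediate should deliver boron to the unhindered terminus and give the linear E,E boronate that keeps the styrene conjugation.

Step 9
Reactants: 12 dienyl boronate; 8 4-(4-oxobutyl)phenyl pivalate
Product: 13 (1E,3S,4S)-3-ethenyl-1,7-bis[4-(pivaloyloxy)phenyl]hept-1-en-4-ol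
Conditions: (R)-TRIP (5 mol %), 4 Å MS, toluene, −30 °C; aqueous work-up
Reagents that add atoms: none
Why: chiral phosphoric acid-catalysed allylboration through a closed chair transition state should react at the γ-carbon of 12, the E geometry setting the anti relationship of C7 and C8 and the catalyst setting Re-face attack (8S).

Step 10
Reactants: 13 (1E,3S,4S)-3-ethenyl-1,7-bis[4-(pivaloyloxy)phenyl]hept-1-en-4-ol
Product: 14 (1E,3S,4S)-3-ethenyl-1,7-bis[4-(pivaloyloxy)phenyl]hept-1-en-4-yl acetate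
Conditions: Ac2O, pyridine, DMAP (cat.), CH2Cl2, rt
Reagents that add atoms: acetic anhydride CC(=O)OC(C)=O
Why: acetylation masks the C8 hydroxyl, which would otherwise relay palladium hydride in step 11, capture the C2 cation as a five-membered ether in step 12 and be oxidised in step 13.

Step 11
Reactants: 14 vinyl acetate; 15 tert-butyl(4-iodophenoxy)dimethylsilane
Product: 16 (1E,3R,4S)-3-[(E)-2-(4-{[tert-butyl(dimethyl)silyl]oxy}phenyl)ethenyl]-1,7-bis[4-(pivaloyloxy)phenyl]hept-1-en-4-yl acetate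
Conditions: Pd(OAc)2 (5 mol %), PPh3 (10 mol %), Ag2CO3, MeCN, 60 °C
Reagents that add atoms: none
Why: Heck arylation should take place at the monosubstituted alkene (the internal styrene inserts far more slowly), silver carbonate suppressing double-bond migration and syn β-hydride elimination giving the E styrene.

Step 12
Reactants: 16 bis-styryl acetate; 6 4-[(3S)-3-hydroxy-5-oxopentyl]phenyl pivalate
Product: 17 (1E,3R,4S)-3-[(2S,3S,4R,6S)-2-(4-{[tert-butyl(dimethyl)silyl]oxy}phenyl)-4-hydroxy-6-{2-[4-(pivaloyloxy)phenyl]ethyl}oxan-3-yl]-1,7-bis[4-(pivaloyloxy)phenyl]hept-1-en-4-yl acetate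
Conditions: Sc(OTf)3 (10 mol %), 4 Å MS, CH2Cl2, −40 to 0 °C
Reagents that add atoms: none
Why: Proposed new method: the scandium-bound aldehyde carbon C4 of 6 is attacked by the β-carbon (C3) of the electron-rich (E)-4-silyloxystyryl arm of 16 (Prins-type alkene–carbonyl addition), which creates a C2 benzylic cation that is an O-silylated p-quinone methide, and the C6 hydroxyl then adds to C2 to close the oxane. The closest known reaction types are the acid-mediated Prins reaction of aryl alkenes with aldehydes, in which an oxygen nucleophile captures the benzylic cation (1,3-dioxane synthesis), and the [4+2] annulation of salicylaldehydes with styrenes to 4-oxygenated 2-arylchromans. The C3–C4 bond forms intermolecularly and the O1–C2 bond closes the six-membered ring in the 6-exo-trig mode onto the exocyclic quinoid carbon C2. C6 comes from 6 and steers the rest: C2 is set under thermodynamic control (the 4-silyloxybenzylic C–O bond ionises reversibly) with the aryl group equatorial and cis to the C6 side chain, C3 is set by a chair-like closure in which the E alkene places the C7 branch equatorial and trans to the aryl group, and C4 follows 1,3-anti induction from the C6 oxygen (polar model), which gives the equatorial alcohol that steps 13 and 14 invert. The step needs site selectivity between the two styryl arms, secured by the donor silyloxy group on one arm against the acyloxy group on the other, and ring-size selectivity in the cation capture, secured by the C8 acetate so that only the C6 hydroxyl can close a ring.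

Step 13
Reactants: 17 equatorial oxan-4-ol
Product: 18 (1E,3R,4S)-3-[(2S,3R,6S)-2-(4-{[tert-butyl(dimethyl)silyl]oxy}phenyl)-4-oxo-6-{2-[4-(pivaloyloxy)phenyl]ethyl}oxan-3-yl]-1,7-bis[4-(pivaloyloxy)phenyl]hept-1-en-4-yl acetate
Conditions: Dess–Martin periodinane, pyridine, CH2Cl2, 0 °C to rt; then DBU (20 mol %), CH2Cl2, rt
Reagents that add atoms: none
Why: Dess–Martin oxidation of the only free hydroxyl should give the oxan-4-one, and DBU should equilibrate C3 (α to the ketone) to the equatorial position trans to the C2 aryl group, so that any C3 or C4 epimer from step 12 converges on 18.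

Step 14
Reactants: 18 oxan-4-one
Product: 20 4-[(1E,3R,4S)-4-hydroxy-7-(4-hydroxyphenyl)-3-[(2S,3S,4S,6S)-4-hydroxy-2-(4-hydroxyphenyl)-6-[2-(4-hydroxyphenyl)ethyl]oxan-3-yl]hept-1-en-1-yl]phenol, via protected axial C4 alcohol 19 (not isolated)
Conditions: LiBH(s-Bu)3 (L-Selectride), THF, −78 °C; then MeOH, K2CO3, 0 °C to rt
Reagents that add atoms: none
Why: the bulky trialkylborohydride should attack the 2,3,6-triequatorial oxan-4-one from the equatorial face to give the axial 4S alcohol cis to the C3 branch, and methanolysis in the same flask should remove the three aryl pivalates, the acetate and the aryl silyl ether.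

Compound list
1 | 4-iodophenol | Oc1ccc(I)cc1 | starting material
2 | 4-iodophenyl pivalate | CC(C)(C)C(=O)Oc1ccc(I)cc1 | intermediate
3 | allyl alcohol | C=CCO | starting material
4 | 4-(3-oxopropyl)phenyl pivalate | CC(C)(C)C(=O)Oc1ccc(CCC=O)cc1 | intermediate
5 | 4-[(3S)-3-hydroxyhex-5-en-1-yl]phenyl pivalate | CC(C)(C)C(=O)Oc1ccc(CC[C@H](O)CC=C)cc1 | intermediate
6 | 4-[(3S)-3-hydroxy-5-oxopentyl]phenyl pivalate | CC(C)(C)C(=O)Oc1ccc(CC[C@H](O)CC=O)cc1 | intermediate
7 | but-3-en-1-ol | C=CCCO | starting material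
8 | 4-(4-oxobutyl)phenyl pivalate | CC(C)(C)C(=O)Oc1ccc(CCCC=O)cc1 | intermediate
9 | acrolein | C=CC=O | starting material
10 | 4-[(1E)-3-oxoprop-1-en-1-yl]phenyl pivalate | CC(C)(C)C(=O)Oc1ccc(/C=C/C=O)cc1 | intermediate
11 | 4-[(1E)-3-hydroxypenta-1,4-dien-1-yl]phenyl pivalate (racemic) | CC(C)(C)C(=O)Oc1ccc(/C=C/C(O)C=C)cc1 | intermediate
12 | 4-[(1E,3E)-5-(4,4,5,5-tetramethyl-1,3,2-dioxaborolan-2-yl)penta-1,3-dien-1-yl]phenyl pivalate | CC(C)(C)C(=O)Oc1ccc(/C=C/C=C/CB2OC(C)(C)C(C)(C)O2)cc1 | intermediate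
13 | (1E,3S,4S)-3-ethenyl-1,7-bis[4-(pivaloyloxy)phenyl]hept-1-en-4-ol | CC(C)(C)C(=O)Oc1ccc(/C=C/[C@H](C=C)[C@@H](O)CCCc2ccc(OC(=O)C(C)(C)C)cc2)cc1 | intermediate
14 | (1E,3S,4S)-3-ethenyl-1,7-bis[4-(pivaloyloxy)phenyl]hept-1-en-4-yl acetate | CC(C)(C)C(=O)Oc1ccc(/C=C/[C@H](C=C)[C@@H](OC(C)=O)CCCc2ccc(OC(=O)C(C)(C)C)cc2)cc1 | intermediate
15 | tert-butyl(4-iodophenoxy)dimethylsilane | CC(C)(C)[Si](C)(C)Oc1ccc(I)cc1 | starting material
16 | (1E,3R,4S)-3-[(E)-2-(4-{[tert-butyl(dimethyl)silyl]oxy}phenyl)ethenyl]-1,7-bis[4-(pivaloyloxy)phenyl]hept-1-en-4-yl acetate | CC(C)(C)C(=O)Oc1ccc(/C=C/[C@H](/C=C/c2ccc(O[Si](C)(C)C(C)(C)C)cc2)[C@@H](OC(C)=O)CCCc2ccc(OC(=O)C(C)(C)C)cc2)cc1 | intermediate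
17 | (1E,3R,4S)-3-[(2S,3S,4R,6S)-2-(4-{[tert-butyl(dimethyl)silyl]oxy}phenyl)-4-hydroxy-6-{2-[4-(pivaloyloxy)phenyl]ethyl}oxan-3-yl]-1,7-bis[4-(pivaloyloxy)phenyl]hept-1-en-4-yl acetate (equatorial 4-OH) | CC(C)(C)C(=O)Oc1ccc(/C=C/[C@H]([C@@H]2[C@@H](c3ccc(O[Si](C)(C)C(C)(C)C)cc3)O[C@@H](CCc3ccc(OC(=O)C(C)(C)C)cc3)C[C@H]2O)[C@@H](OC(C)=O)CCCc2ccc(OC(=O)C(C)(C)C)cc2)cc1 | intermediate
18 | (1E,3R,4S)-3-[(2S,3R,6S)-2-(4-{[tert-butyl(dimethyl)silyl]oxy}phenyl)-4-oxo-6-{2-[4-(pivaloyloxy)phenyl]ethyl}oxan-3-yl]-1,7-bis[4-(pivaloyloxy)phenyl]hept-1-en-4-yl acetate | CC(C)(C)C(=O)Oc1ccc(/C=C/[C@H]([C@@H]2[C@@H](c3ccc(O[Si](C)(C)C(C)(C)C)cc3)O[C@@H](CCc3ccc(OC(=O)C(C)(C)C)cc3)CC2=O)[C@@H](OC(C)=O)CCCc2ccc(OC(=O)C(C)(C)C)cc2)cc1 | intermediate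
19 | (1E,3R,4S)-3-[(2S,3S,4S,6S)-2-(4-{[tert-butyl(dimethyl)silyl]oxy}phenyl)-4-hydroxy-6-{2-[4-(pivaloyloxy)phenyl]ethyl}oxan-3-yl]-1,7-bis[4-(pivaloyloxy)phenyl]hept-1-en-4-yl acetate (axial 4-OH) | CC(C)(C)C(=O)Oc1ccc(/C=C/[C@H]([C@@H]2[C@@H](c3ccc(O[Si](C)(C)C(C)(C)C)cc3)O[C@@H](CCc3ccc(OC(=O)C(C)(C)C)cc3)C[C@@H]2O)[C@@H](OC(C)=O)CCCc2ccc(OC(=O)C(C)(C)C)cc2)cc1 | intermediate
20 | 4-[(1E,3R,4S)-4-hydroxy-7-(4-hydroxyphenyl)-3-[(2S,3S,4S,6S)-4-hydroxy-2-(4-hydroxyphenyl)-6-[2-(4-hydroxyphenyl)ethyl]oxan-3-yl]hept-1-en-1-yl]phenol | Oc1ccc(/C=C/[C@H]([C@@H]2[C@@H](c3ccc(O)cc3)O[C@@H](CCc3ccc(O)cc3)C[C@@H]2O)[C@@H](O)CCCc2ccc(O)cc2)cc1 | target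

Total step count: 14. Longest linear sequence: 10 steps (steps 1, 6, 7, 8, 9, 10, 11, 12, 13, 14).

Steps most likely to fail

1. Step 12 (Proposed new method). The free β-hydroxy aldehyde may dehydrate or self-acetalise faster than the hindered styrene attacks it, or the C2 cation may lose a proton instead of closing the ring. Fallback by known chemistry, setting out from 14 and 5 and coming back at 17: cross-metathesis of the two terminal alkenes (second-generation Hoveyda–Grubbs catalyst, CH2Cl2, 40 °C) should give (1E,3S,4S)-3-[(1E,4S)-4-hydroxy-6-{4-(pivaloyloxy)phenyl}hex-1-en-1-yl]-1,7-bis[4-(pivaloyloxy)phenyl]hept-1-en-4-yl acetate F1. A Prins cyclisation of F1 with commercial 4-[(tert-butyldimethylsilyl)oxy]benzaldehyde (TFA, CH2Cl2, 0 °C) should then close the oxane through the chair oxocarbenium ion, the E alkene placing the C3 branch equatorial and trifluoroacetate entering equatorially at C4, to give the C4 trifluoroacetate of 17 F2. Mild methanolysis (NaHCO3, MeOH, rt) returns 17.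

2. Step 11. β-Hydride elimination toward the bis-allylic methine, or palladium hydride migration of a double bond into conjugation with the other styrene, would destroy the skipped diene. Fallback, setting out from 14 and coming back at 16: cross-metathesis of the terminal vinyl group with commercial tert-butyldimethyl(4-vinylphenoxy)silane (second-generation Hoveyda–Grubbs catalyst, CH2Cl2, 40 °C) should give 16 directly without any palladium hydride. The slower-reacting internal styrene is expected to stay out of the exchange.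

3. Step 8. Regio- and E/Z control may be lost in the pentadienyl-palladium intermediate, or the bis-allylic cation may be trapped by methanol. Fallback, setting out from 10 and coming back at 12 (it replaces steps 7 and 8): boron-Wittig olefination of 10 with bis[(pinacolato)boryl]methane and lithium 2,2,6,6-tetramethylpiperidide (THF, −78 °C to rt) should give 4-[(1E,3E)-4-(4,4,5,5-tetramethyl-1,3,2-dioxaborolan-2-yl)buta-1,3-dien-1-yl]phenyl pivalate F3. Matteson homologation of F3 with chloromethyllithium made in the flask (BrCH2Cl, n-BuLi, THF, −78 °C to rt) inserts the CH2 group between the diene and boron and gives 12 with defined E,E geometry.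

Further compounds
F1 | step 12 | (1E,3S,4S)-3-[(1E,4S)-4-hydroxy-6-{4-(pivaloyloxy)phenyl}hex-1-en-1-yl]-1,7-bis[4-(pivaloyloxy)phenyl]hept-1-en-4-yl acetate | CC(C)(C)C(=O)Oc1ccc(/C=C/[C@H](/C=C/C[C@@H](O)CCc2ccc(OC(=O)C(C)(C)C)cc2)[C@@H](OC(C)=O)CCCc2ccc(OC(=O)C(C)(C)C)cc2)cc1
F2 | step 12 | (2S,3S,4R,6S)-3-[(1E,3R,4S)-4-acetoxy-1,7-bis{4-(pivaloyloxy)phenyl}hept-1-en-3-yl]-2-(4-{[tert-butyl(dimethyl)silyl]oxy}phenyl)-6-{2-[4-(pivaloyloxy)phenyl]ethyl}oxan-4-yl trifluoroacetate | CC(C)(C)C(=O)Oc1ccc(/C=C/[C@H]([C@@H]2[C@@H](c3ccc(O[Si](C)(C)C(C)(C)C)cc3)O[C@@H](CCc3ccc(OC(=O)C(C)(C)C)cc3)C[C@H]2OC(=O)C(F)(F)F)[C@@H](OC(C)=O)CCCc2ccc(OC(=O)C(C)(C)C)cc2)cc1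
F0 | step 11 | none | none
F3 | step 8 | 4-[(1E,3E)-4-(4,4,5,5-tetramethyl-1,3,2-dioxaborolan-2-yl)buta-1,3-dien-1-yl]phenyl pivalate | CC(C)(C)C(=O)Oc1ccc(/C=C/C=C/B2OC(C)(C)C(C)(C)O2)cc1
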